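(Its constants are made up; the run is a simulation.)

Neighbouring flasks hold the same charges of substrate and coupling partner and differ in when each goes in, so I want a number that cares about the order of entry and not about the clock.

| flask | substrate | coupling partner | time | remark |
|---|---|---|---|---|
| dusk | 0.020 M (fed, over 2.5 h) | 0.0140 M | 6.0 h | all else is in the flask from the start; the feed brings no volume worth counting |
| noon | 0.020 M (in portions, 3, over 2.5 h) | 0.0140 M | 6.0 h | first portion at the start, last at 2.5 h |
| autumn | 0.020 M | 0.0140 M | 6.0 h | everything together at the start |
| midnight | 0.020 M | 0.0140 M (fed, over 2.5 h) | 6.0 h | all else is in the flask from the start; the feed brings no volume worth counting |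

    2 coupling partner → self-condensation product (k1 = 0.022 L mol⁻¹ s⁻¹)
    substrate + coupling partner → isomer of the product (k2 = 4.8 × 10⁻⁴ L mol⁻¹ s⁻¹)
    substrate + coupling partner → target (k3 = 0.013 L mol⁻¹ s⁻¹)
    substrate + coupling partner → second isomer (k4 = 0.0020 L mol⁻¹ s⁻¹)

* the flask that comes out highest in amount of target, in percent of the substrate charged, or "all alike" when all lie within 1.5 percentage points (dusk / noon / autumn / midnight / all alike)
* target at the end, in percent of the substrate charged, dusk
* target at the end, in percent of the substrate charged, noon
* target at the end, in percent of the substrate charged, autumn
* target at the end, in percent of the substrate charged, midnight

The coupling partner is the limiting reagent, its charge being below that of substrate, and it has two exits. It meets substrate through the cross steps, whose constants add to 0.0155 L mol⁻¹ s⁻¹, or it meets itself, two at each turn. Dividing the rate of one exit by the other removes time. What stays is a selectivity factor, twice the self-condensation constant over the summed cross constant, 2.84. Multiplied by partner over substrate, it gives the waste ratio: partner lost to itself per partner lost to substrate.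

I try this on autumn, where the ratio starts at 1.99. The first lifetime of the partner there, 0.300 h, is far shorter than 6.0 h, so I let the partner react to its end. The target takes 84.0% of the cross turnover.

One way holds substrate at its charge. The share of partner reaching substrate is then the logarithm of one plus the ratio, divided by the ratio, 55.0%, which puts target at 32.4% of the substrate charged.

The other way integrates partner against substrate, with no time in it, and leaves 63.8% of the substrate, so target comes to 30.4%. The two part by 1.9 percentage points. The first cheats, because substrate falls below the charge it held fixed, so late partner meets less substrate than it allowed. I commit to the second.

For the order I compare the partner's share at the first moment of each flask, and I expect midnight highest, then autumn, noon and dusk.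

The forecast names midnight, with 15.5% for dusk, 18.2% for noon, 30.2% for autumn and 37.5% for midnight, the last between 35% and 40%. Its ground is that feeding the partner slowly into the substrate “keeps its concentration low and favours the cross-reaction”. Its autumn value lies 0.21 points under mine.

Target ends at 15.4% in dusk, 18.7% in noon, 30.2% in autumn and 38.2% in midnight, so midnight stands highest, as the forecast said. Midnight's target moves 5 points, out of the forecast's range, at a partner charge of 0.0113 M or 0.0172 M, with the other amounts and the time held. On midnight's amounts at the end of the feed, 2.50 h, the selectivity factor gives a waste ratio of 0.815, a value for that moment alone. Summed up to 6.00 h, partner lost to itself per partner lost to substrate stands at 0.514 in midnight, lower than the 0.938 of autumn.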